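**Strategy.** Carbons are numbered C1 (benzylic CH2) to C15 along the diterpene chain. The cyclohexane C2–C3–C4–C5–C6–C7 is treated as the six-membered ring of a bicyclo[3.2.1]octadiene: C2 and C6 flank quaternary C7 exactly as the termini of a 5,5-disubstituted cyclopentadiene flank its sp3 carbon, and C3 (the methylene-bearing carbon) is a carbenoid carbon. A rhodium vinylcarbenoid adds to a racemic 1-silyloxy-5-cyano-5-methylcyclopentadiene; cyclopropanation then Cope shift forge C2–C3 and C5–C6 at once and fix C2, C6 and C7. Glycol cleavage of the two-carbon bridge later bares the C6 ketone and the C1 aldehyde.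

Key step: step 5

Remark (labels): the diene carbon excised in step 7 is called Cx; C3' is the ester carbon on C3 that ends as the exocyclic CH2; stereodescriptors not written out are fixed by the SMILES in the compound list.
Remark (assumption): Rh2(R-DOSP)4 is assumed to consume the (R)-enantiomer of diene 4 on its nitrile face; if the sense is opposite, Rh2(S-DOSP)4 is used.
Remark (assumption): the L-fructose-derived ketone is assumed to be the enantiomer that gives the (10S,11S)-epoxide in step 25.

**Core: steps 1–7**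

Step 1
Reactants: 1 2-oxocyclopentane-1-carbonitrile
Product: 2 1-methyl-2-oxocyclopentane-1-carbonitrile (racemic)
Conditions: MeI, K2CO3, acetone, reflux
Reagents that add atoms: iodomethane CI
Why: C-alkylation (SN2) of the stabilised α-cyano ketone enolate builds the quaternary carbon that becomes C7, and no stereocontrol is needed because the racemate is resolved kinetically in step 5.

Step 2
Reactants: 2 1-methyl-2-oxocyclopentane-1-carbonitrile
Product: 3 1-methyl-2-oxocyclopent-3-ene-1-carbonitrile (racemic)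
Conditions: IBX, DMSO/PhF, 70 °C
Reagents that add atoms: none
Why: IBX α,β-dehydrogenation of the ketone can only take place on the CH2–CH2 side because the other α-carbon is quaternary.

Step 3
Reactants: 3 1-methyl-2-oxocyclopent-3-ene-1-carbonitrile
Product: 4 1-methyl-2-(triethylsilyloxy)cyclopenta-2,4-diene-1-carbonitrile (racemic)
Conditions: TESOTf, Et3N, CH2Cl2, 0 °C
Reagents that add atoms: triethylsilyl triflate CC[Si](CC)(CC)OS(=O)(=O)C(F)(F)F
Why: soft enolisation can only remove a γ-hydrogen, giving the fully conjugated silyl dienol ether, which cannot undergo 1,5-hydrogen shifts because its sp3 carbon is quaternary.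

Step 4
Reactants: 5 methyl but-3-enoate
Product: 6 methyl 2-diazobut-3-enoate
Conditions: 4-acetamidobenzenesulfonyl azide, DBU, MeCN, 0 °C; used at once
Reagents that add atoms: 4-acetamidobenzenesulfonyl azide CC(=O)Nc1ccc(cc1)S(=O)(=O)N=[N+]=[N-]
Why: Regitz diazo transfer to the dienolate of the β,γ-unsaturated ester occurs at the α-carbon and the vinyldiazoacetate is used immediately because it slowly cyclises to a pyrazole.

Step 5
Reactants: 4 1-methyl-2-(triethylsilyloxy)cyclopenta-2,4-diene-1-carbonitrile (racemic, 3 equiv); 6 methyl 2-diazobut-3-enoate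
Product: 8 methyl 8-cyano-8-methyl-5-(triethylsilyloxy)bicyclo[3.2.1]octa-2,6-diene-2-carboxylate (nitrile syn to the three-carbon bridge), via cis-divinylcyclopropane 7 (not isolated)
Conditions: Rh2(R-DOSP)4 [dirhodium tetrakis((R)-N-(4-dodecylbenzenesulfonyl)prolinate)] (1 mol %), pentane, −78 °C → rt, slow addition of 6
Reagents that add atoms: none
Why: The divalent-rhodium carbenoid from 6 cyclopropanates the disubstituted C1=C2 double bond of the diene, its carbenoid carbon C3 bonding first to the terminus C2 remote from the silyloxy group, and the resulting cis-divinylcyclopropane 7 undergoes a [3,3] Cope shift through a boat transition state that forms C5–C6 at the silyloxy-bearing carbon; the closest known reaction type is the tandem cyclopropanation/Cope rearrangement (formal [4+3] cycloaddition) of vinyldiazoacetates with cyclopentadienes and 1-oxygenated dienes. The cyclopropane closes by concerted asynchronous [2+1] addition and the seven-membered ring, and with it the C2–C3–C4–C5–C6–C7 ring, by the suprafacial Cope step, so C2 and C6 are necessarily cis-bridged. The face is set by C7: the carbenoid should approach syn to the small, linear, σ-accepting nitrile and anti to methyl, which puts the nitrile (future C8) over the new three-carbon bridge and the methyl on the side of C1. Absolute configuration comes from the catalyst, which is expected to consume the (R)-enantiomer of excess racemic 4 on its nitrile face (kinetic resolution). The step needs site selectivity (cis-disubstituted alkene over the hindered trisubstituted silyl enol ether), cyclopropanation rather than zwitterionic [3+2] annulation (non-polar solvent, donor/acceptor carbenoid) and the cis-divinyl geometry that donor/acceptor carbenoids deliver.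

Step 6
Reactants: 8 methyl 8-cyano-8-methyl-5-(triethylsilyloxy)bicyclo[3.2.1]octa-2,6-diene-2-carboxylate
Product: 9 methyl 8-cyano-5-hydroxy-8-methylbicyclo[3.2.1]octa-2,6-diene-2-carboxylate
Conditions: HF·pyridine, THF, 0 °C → rt
Reagents that add atoms: none
Why: fluoride-driven Si–O cleavage under acidic buffering frees the bridgehead alcohol without forming the alkoxide that could fragment by retro-aldol or oxy-Cope pathways.

Step 7
Reactants: 9 methyl 8-cyano-5-hydroxy-8-methylbicyclo[3.2.1]octa-2,6-diene-2-carboxylate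
Product: 11 methyl 5-cyano-6-formyl-5-methyl-4-oxocyclohex-1-ene-1-carboxylate (formyl cis to methyl), via triol 10 (not isolated)
Conditions: OsO4 (2 mol %), NaIO4, 2,6-lutidine, dioxane/H2O, rt
Reagents that add atoms: sodium periodate [Na+].[O-]I(=O)(=O)=O; osmium tetroxide O=[Os](=O)(=O)=O
Why: Lemieux–Johnson cleavage dihydroxylates the strained electron-rich bridge alkene in preference to the enoate and periodate then cuts the 1,2,3-triol twice, expelling Cx as formic acid and leaving C6 as ketone and C1 as aldehyde with C2 and C7 untouched.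

**Aryl iodide: steps 8–9**

Step 8
Reactants: 12 tert-butyl 4-hydroxybenzoate
Product: 13 tert-butyl 4-hydroxy-3-iodobenzoate
Conditions: N-iodosuccinimide, TsOH (10 mol %), MeCN, rt
Reagents that add atoms: N-iodosuccinimide O=C1CCC(=O)N1I
Why: electrophilic aromatic iodination is directed ortho to the hydroxyl because the para position is blocked and the ester deactivates its own ortho positions.

Step 9
Reactants: 13 tert-butyl 4-hydroxy-3-iodobenzoate
Product: 14 tert-butyl 3-iodo-4-(triisopropylsilyloxy)benzoate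
Conditions: TIPSCl, imidazole, DMF, rt
Reagents that add atoms: chlorotriisopropylsilane CC(C)[Si](Cl)(C(C)C)C(C)C
Why: silylation of the phenol gives an aryl silyl ether that should survive chromium, Lewis acid, hydride and mild aqueous base and is removed last by fluoride.

**Arylation, C6 alcohol and vinyl group: steps 10–14**

Step 10
Reactants: 11 methyl 5-cyano-6-formyl-5-methyl-4-oxocyclohex-1-ene-1-carboxylate; 14 tert-butyl 3-iodo-4-(triisopropylsilyloxy)benzoate
Product: 15 methyl 6-{[5-(tert-butoxycarbonyl)-2-(triisopropylsilyloxy)phenyl](hydroxy)methyl}-5-cyano-5-methyl-4-oxocyclohex-1-ene-1-carboxylate (C1 epimers)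
Conditions: CrCl2 (5 equiv), NiCl2 (1 mol %), DMF/DMSO, rt
Reagents that add atoms: none
Why: in the Nozaki–Hiyama–Kishi reaction the non-basic arylchromium reagent adds only to the aldehyde, sparing ketone, esters and nitrile and the epimerisable C2, and the new C1 carbinol centre is removed in step 12.

Step 11
Reactants: 15 methyl 6-{[5-(tert-butoxycarbonyl)-2-(triisopropylsilyloxy)phenyl](hydroxy)methyl}-5-cyano-5-methyl-4-oxocyclohex-1-ene-1-carboxylate
Product: 16 methyl 6-{[5-(tert-butoxycarbonyl)-2-(triisopropylsilyloxy)phenyl](hydroxy)methyl}-5-cyano-4-hydroxy-5-methylcyclohex-1-ene-1-carboxylate (C6 hydroxyl trans to the C1 arm and to methyl)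
Conditions: Me4NBH(OAc)3, MeCN/AcOH, −20 → 0 °C
Reagents that add atoms: none
Why: in this hydroxyl-directed triacetoxyborohydride reduction the C1 carbinol, held pseudoaxial on C2 by allylic strain with the ester and therefore 1,3-syn to one face of the C6 ketone, binds boron and delivers hydride internally to that face, so the new C6 hydroxyl ends trans to C1 and to the C7 methyl.

Step 12
Reactants: 16 methyl 6-{[5-(tert-butoxycarbonyl)-2-(triisopropylsilyloxy)phenyl](hydroxy)methyl}-5-cyano-4-hydroxy-5-methylcyclohex-1-ene-1-carboxylate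
Product: 17 methyl 6-{[5-(tert-butoxycarbonyl)-2-(triisopropylsilyloxy)phenyl]methyl}-5-cyano-4-hydroxy-5-methylcyclohex-1-ene-1-carboxylate
Conditions: Et3SiH, BF3·OEt2, CH2Cl2, −78 → −30 °C
Reagents that add atoms: none
Why: ionic hydrogenation removes only the benzylic hydroxyl, through a cation stabilised by the ortho silyloxy group and trapped by silane, while the secondary C6 carbinol cannot ionise and the tert-butyl ester should survive at low temperature.

Step 13
Reactants: 17 methyl 6-{[5-(tert-butoxycarbonyl)-2-(triisopropylsilyloxy)phenyl]methyl}-5-cyano-4-hydroxy-5-methylcyclohex-1-ene-1-carboxylate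
Product: 18 tert-butyl 3-{[6-formyl-5-hydroxy-2-(hydroxymethyl)-6-methylcyclohex-2-en-1-yl]methyl}-4-(triisopropylsilyloxy)benzoate
Conditions: i-Bu2AlH (5 equiv), CH2Cl2, −78 °C; aq. potassium sodium tartrate, then dilute tartaric acid
Reagents that add atoms: water O
Why: the aluminium hydride reduces the nitrile to the aldimine (aldehyde C8 after hydrolysis) and the enoate by 1,2-addition to the allylic alcohol in one operation, while the hindered electron-rich aryl tert-butyl ester is expected to survive at −78 °C.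

Step 14
Reactants: 18 tert-butyl 3-{[6-formyl-5-hydroxy-2-(hydroxymethyl)-6-methylcyclohex-2-en-1-yl]methyl}-4-(triisopropylsilyloxy)benzoate
Product: 19 tert-butyl 3-{[6-ethenyl-5-hydroxy-2-(hydroxymethyl)-6-methylcyclohex-2-en-1-yl]methyl}-4-(triisopropylsilyloxy)benzoate
Conditions: Ph3PCH3Br, KN(SiMe3)2 (excess), THF, −78 → 0 °C
Reagents that add atoms: methyltriphenylphosphonium bromide C[P+](c1ccccc1)(c1ccccc1)c1ccccc1.[Br-]
Why: Wittig methylenation of the neopentylic aldehyde at low temperature, with both hydroxyls carried as alkoxides, should outrun retro-aldol opening and installs the C8=C9 vinyl group.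

**Side-chain fragment: steps 15–19**

Step 15
Reactants: 20 pent-4-ynoic acid
Product: 21 N-methoxy-N-methylpent-4-ynamide
Conditions: MeNHOMe·HCl, EDC·HCl, Et3N, DMAP (catalytic), CH2Cl2, rt
Reagents that add atoms: N,O-dimethylhydroxylamine hydrochloride CNOC.Cl
Why: carbodiimide amidation gives the Weinreb amide, which stops acyl substitution at the ketone stage in the next step.

Step 16
Reactants: 21 N-methoxy-N-methylpent-4-ynamide
Product: 22 2-methylhept-1-en-6-yn-3-one
Conditions: isopropenylmagnesium bromide (2.5 equiv), THF, 0 °C; cold 1 M HCl quench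
Reagents that add atoms: isopropenylmagnesium bromide CC(=C)[Mg]Br
Why: Weinreb ketone synthesis, in which the stable magnesium chelate releases the enone only on acidic quench and the first equivalent of Grignard reagent merely deprotonates the alkyne.

Step 17
Reactants: 22 2-methylhept-1-en-6-yn-3-one
Product: 23 (S)-2-methylhept-1-en-6-yn-3-ol
Conditions: (R)-2-methyl-CBS-oxazaborolidine (20 mol %), catecholborane, toluene, −78 °C
Reagents that add atoms: none
Why: Corey–Bakshi–Shibata reduction with the isopropenyl group as the large substituent delivers hydride to one enantioface and sets C14 as S, and catecholborane at −78 °C leaves alkyne and alkene untouched.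

Step 18
Reactants: 23 (S)-2-methylhept-1-en-6-yn-3-ol
Product: 25 (3S,6E)-7-iodo-2,6-dimethylhepta-1,6-dien-3-ol, via alkenylalane 24 (not isolated)
Conditions: AlMe3 (3.5 equiv), Cp2ZrCl2 (0.5 equiv), CH2Cl2, 0 °C → rt; then I2, THF, −30 → 0 °C
Reagents that add atoms: trimethylaluminium C[Al](C)C; iodine II
Why: zirconium-catalysed Negishi carboalumination adds methyl and aluminium syn across the terminal alkyne (methyl on the internal carbon) and iodinolysis with retention gives the E-trisubstituted vinyl iodide, the free hydroxyl being carried as its aluminium alkoxide.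

Step 19
Reactants: 25 (3S,6E)-7-iodo-2,6-dimethylhepta-1,6-dien-3-ol
Product: 26 triethyl{[(3S,6E)-7-iodo-2,6-dimethylhepta-1,6-dien-3-yl]oxy}silane
Conditions: TESCl, imidazole, CH2Cl2, 0 °C
Reagents that add atoms: chlorotriethylsilane CC[Si](Cl)(CC)CC
Why: silylation masks the C14 hydroxyl during the Mitsunobu and Appel steps and is later removed by dilute acid without touching the aryl silyl ether.

**Fragment union and endgame: steps 20–27**

Step 20
Reactants: 19 tert-butyl 3-{[6-ethenyl-5-hydroxy-2-(hydroxymethyl)-6-methylcyclohex-2-en-1-yl]methyl}-4-(triisopropylsilyloxy)benzoate; 26 triethyl{[(3S,6E)-7-iodo-2,6-dimethylhepta-1,6-dien-3-yl]oxy}silane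
Product: 28 tert-butyl 3-{[6-[(3E,7S)-4,8-dimethyl-7-(triethylsilyloxy)nona-3,8-dien-1-yl]-5-hydroxy-2-(hydroxymethyl)-6-methylcyclohex-2-en-1-yl]methyl}-4-(triisopropylsilyloxy)benzoate, via B-alkyl-9-BBN 27 (not isolated)
Conditions: 9-BBN (excess), THF, rt; then 26, PdCl2(dppf) (5 mol %), AsPh3, K3PO4 (3 M aq.), DMF, rt
Reagents that add atoms: none
Why: anti-Markovnikov hydroboration of the only monosubstituted alkene (the trisubstituted ring alkene is inert to 9-BBN and the hydroxyls are tolerated with excess borane) followed by B-alkyl Suzuki–Miyaura coupling forms C9–C10 with retention of the E geometry.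

Step 21
Reactants: 28 tert-butyl 3-{[6-[(3E,7S)-4,8-dimethyl-7-(triethylsilyloxy)nona-3,8-dien-1-yl]-5-hydroxy-2-(hydroxymethyl)-6-methylcyclohex-2-en-1-yl]methyl}-4-(triisopropylsilyloxy)benzoate
Product: 31 tert-butyl 3-{[6-[(3E,7S)-4,8-dimethyl-7-(triethylsilyloxy)nona-3,8-dien-1-yl]-5-hydroxy-6-methyl-2-methylidenecyclohexyl]methyl}-4-(triisopropylsilyloxy)benzoate, via allyl sulfonylhydrazine 29 (not isolated), via allylic diazene 30 (not isolated)
Conditions: 2-nitrobenzenesulfonylhydrazide, PPh3, DEAD, THF, −30 °C; then rt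
Reagents that add atoms: none
Why: Mitsunobu displacement of the primary allylic hydroxyl by the sulfonylhydrazide (the hindered C6 carbinol is inert), loss of sulfinic acid and retro-ene extrusion of N2 from the allylic diazene deliver hydrogen to C4 and shift the alkene to the exocyclic C3=CH2 position (reductive 1,3-transposition).

Step 22
Reactants: 31 tert-butyl 3-{[6-[(3E,7S)-4,8-dimethyl-7-(triethylsilyloxy)nona-3,8-dien-1-yl]-5-hydroxy-6-methyl-2-methylidenecyclohexyl]methyl}-4-(triisopropylsilyloxy)benzoate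
Product: 32 tert-butyl 3-{[5-bromo-6-[(3E,7S)-4,8-dimethyl-7-(triethylsilyloxy)nona-3,8-dien-1-yl]-6-methyl-2-methylidenecyclohexyl]methyl}-4-(triisopropylsilyloxy)benzoate (bromine cis to methyl and to the C1 arm)
Conditions: CBr4, PPh3, 2,6-lutidine, toluene, 0 → 60 °C
Reagents that add atoms: tetrabromomethane BrC(Br)(Br)Br
Why: Appel bromination proceeds by SN2 inversion of the axial C6 oxyphosphonium to the equatorial bromide, as is known for axial neopentylic cyclohexanols, and no other free hydroxyl is present.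

Step 23
Reactants: 32 tert-butyl 3-{[5-bromo-6-[(3E,7S)-4,8-dimethyl-7-(triethylsilyloxy)nona-3,8-dien-1-yl]-6-methyl-2-methylidenecyclohexyl]methyl}-4-(triisopropylsilyloxy)benzoate
Product: 34 3-{[5-bromo-6-[(3E,7S)-7-hydroxy-4,8-dimethylnona-3,8-dien-1-yl]-6-methyl-2-methylidenecyclohexyl]methyl}-4-(triisopropylsilyloxy)benzoic acid, via trimethylsilyl ester 33 (not isolated)
Conditions: TMSOTf, 2,6-lutidine, CH2Cl2, 0 °C; then 1 M HCl, THF, 0 °C
Reagents that add atoms: none
Why: silyl triflate converts the tert-butyl ester into its silyl ester with loss of isobutene under buffered non-protic conditions that spare the alkenes, and the dilute acid work-up hydrolyses the silyl ester and the alkyl triethylsilyl ether but not the aryl silyl ether.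

Step 24
Reactants: 34 3-{[5-bromo-6-[(3E,7S)-7-hydroxy-4,8-dimethylnona-3,8-dien-1-yl]-6-methyl-2-methylidenecyclohexyl]methyl}-4-(triisopropylsilyloxy)benzoic acid
Product: 36 15-membered macrolactone (C14 benzoate; C10=C11 E-alkene; phenol as triisopropylsilyl ether), via mixed anhydride 35 (not isolated)
Conditions: 2,4,6-trichlorobenzoyl chloride, Et3N, THF, rt; then DMAP, toluene, 60 °C, high dilution
Reagents that add atoms: none
Why: Yamaguchi macrolactonisation acylates the C14 hydroxyl through the mixed anhydride and acylpyridinium ion with retention at C14, the phenol being protected and the acid unhindered.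

Step 25
Reactants: 36 15-membered macrolactone
Product: 37 (10S,11S)-10,11-epoxide of macrolactone 36
Conditions: L-fructose-derived ketone (1,2:4,5-di-O-isopropylidene-erythro-2,3-hexodiulo-2,6-pyranose, 0.4 equiv), KHSO5 (triple salt), K2CO3, Bu4NHSO4, MeCN/dimethoxymethane/aq. buffer pH 10.5, 0 °C
Reagents that add atoms: potassium peroxymonosulfate [K+].[O-]S(=O)(=O)OO
Why: Shi epoxidation through a spiro dioxirane transition state selects the only trisubstituted alkene (the 1,1-disubstituted ones are poor substrates and the isopropenyl group is deactivated as an allylic ester) and the ketone enantiomer sets C10 and C11.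

Step 26
Reactants: 37 (10S,11S)-10,11-epoxide of macrolactone 36
Product: 38 bromophycolide E triisopropylsilyl ether
Conditions: Li2NiBr4, THF, 0 °C → rt
Reagents that add atoms: dilithium tetrabromonickelate [Li+].[Li+].[Ni+2].[Br-].[Br-].[Br-].[Br-]
Why: the soft bromide opens the epoxide by SN2 at the less substituted carbon C10 with inversion and leaves the C11–O bond intact, giving the anti bromohydrin (10R,11S) under non-basic conditions.

Step 27
Reactants: 38 bromophycolide E triisopropylsilyl ether
Product: 39 bromophycolide E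
Conditions: HF·pyridine, THF/pyridine, 0 °C
Reagents that add atoms: none
Why: acidic fluoride cleaves the aryl silyl ether without the base that would close the bromohydrin to an epoxide or open the lactone.

**Compound list**

1 | 2-oxocyclopentane-1-carbonitrile | N#CC1CCCC1=O | starting material
2 | 1-methyl-2-oxocyclopentane-1-carbonitrile (racemic) | CC1(C#N)CCCC1=O | intermediate
3 | 1-methyl-2-oxocyclopent-3-ene-1-carbonitrile (racemic) | CC1(C#N)CC=CC1=O | intermediate
4 | 1-methyl-2-(triethylsilyloxy)cyclopenta-2,4-diene-1-carbonitrile (racemic) | CC1(C#N)C=CC=C1O[Si](CC)(CC)CC | intermediate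
5 | methyl but-3-enoate | C=CCC(=O)OC | starting material
6 | methyl 2-diazobut-3-enoate | C=CC(=[N+]=[N-])C(=O)OC | intermediate
7 | methyl 4-cyano-6-ethenyl-4-methyl-3-(triethylsilyloxy)bicyclo[3.1.0]hex-2-ene-6-carboxylate (cyclopropane on the nitrile face; vinyl endo) | N#C[C@@]1(C)[C@H]2[C@@](C(=O)OC)(C=C)[C@H]2C=C1O[Si](CC)(CC)CC | intermediate
8 | methyl 8-cyano-8-methyl-5-(triethylsilyloxy)bicyclo[3.2.1]octa-2,6-diene-2-carboxylate (nitrile syn to the three-carbon bridge) | N#C[C@@]1(C)[C@H]2C(C(=O)OC)=CC[C@]1(O[Si](CC)(CC)CC)C=C2 | intermediate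
9 | methyl 8-cyano-5-hydroxy-8-methylbicyclo[3.2.1]octa-2,6-diene-2-carboxylate | N#C[C@@]1(C)[C@H]2C(C(=O)OC)=CC[C@]1(O)C=C2 | intermediate
10 | methyl 8-cyano-5,6,7-trihydroxy-8-methylbicyclo[3.2.1]oct-2-ene-2-carboxylate (cis-6,7-diol) | N#C[C@@]1(C)[C@H]2C(C(=O)OC)=CC[C@]1(O)C(O)C2O | intermediate
11 | methyl 5-cyano-6-formyl-5-methyl-4-oxocyclohex-1-ene-1-carboxylate (formyl cis to methyl) | N#C[C@@]1(C)[C@H](C=O)C(C(=O)OC)=CCC1=O | intermediate
12 | tert-butyl 4-hydroxybenzoate | CC(C)(C)OC(=O)c1ccc(O)cc1 | starting material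
13 | tert-butyl 4-hydroxy-3-iodobenzoate | CC(C)(C)OC(=O)c1ccc(O)c(I)c1 | intermediate
14 | tert-butyl 3-iodo-4-(triisopropylsilyloxy)benzoate | CC(C)(C)OC(=O)c1ccc(O[Si](C(C)C)(C(C)C)C(C)C)c(I)c1 | intermediate
15 | methyl 6-{[5-(tert-butoxycarbonyl)-2-(triisopropylsilyloxy)phenyl](hydroxy)methyl}-5-cyano-5-methyl-4-oxocyclohex-1-ene-1-carboxylate (C1 epimers) | N#C[C@@]1(C)[C@H](C(O)c2cc(ccc2O[Si](C(C)C)(C(C)C)C(C)C)C(=O)OC(C)(C)C)C(C(=O)OC)=CCC1=O | intermediate
16 | methyl 6-{[5-(tert-butoxycarbonyl)-2-(triisopropylsilyloxy)phenyl](hydroxy)methyl}-5-cyano-4-hydroxy-5-methylcyclohex-1-ene-1-carboxylate (ring hydroxyl trans to methyl and to the C1 arm) | N#C[C@@]1(C)[C@H](C(O)c2cc(ccc2O[Si](C(C)C)(C(C)C)C(C)C)C(=O)OC(C)(C)C)C(C(=O)OC)=CC[C@H]1O | intermediate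
17 | methyl 6-{[5-(tert-butoxycarbonyl)-2-(triisopropylsilyloxy)phenyl]methyl}-5-cyano-4-hydroxy-5-methylcyclohex-1-ene-1-carboxylate | N#C[C@@]1(C)[C@H](Cc2cc(ccc2O[Si](C(C)C)(C(C)C)C(C)C)C(=O)OC(C)(C)C)C(C(=O)OC)=CC[C@H]1O | intermediate
18 | tert-butyl 3-{[6-formyl-5-hydroxy-2-(hydroxymethyl)-6-methylcyclohex-2-en-1-yl]methyl}-4-(triisopropylsilyloxy)benzoate | O=C[C@@]1(C)[C@H](Cc2cc(ccc2O[Si](C(C)C)(C(C)C)C(C)C)C(=O)OC(C)(C)C)C(CO)=CC[C@H]1O | intermediate
19 | tert-butyl 3-{[6-ethenyl-5-hydroxy-2-(hydroxymethyl)-6-methylcyclohex-2-en-1-yl]methyl}-4-(triisopropylsilyloxy)benzoate | C=C[C@@]1(C)[C@H](Cc2cc(ccc2O[Si](C(C)C)(C(C)C)C(C)C)C(=O)OC(C)(C)C)C(CO)=CC[C@H]1O | intermediate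
20 | pent-4-ynoic acid | C#CCCC(=O)O | starting material
21 | N-methoxy-N-methylpent-4-ynamide | C#CCCC(=O)N(C)OC | intermediate
22 | 2-methylhept-1-en-6-yn-3-one | C=C(C)C(=O)CCC#C | intermediate
23 | (S)-2-methylhept-1-en-6-yn-3-ol | C=C(C)[C@@H](O)CCC#C | intermediate
24 | (E)-alkenyl(dimethyl)alane of 23, hydroxyl as dimethylaluminium alkoxide | C=C(C)[C@@H](O[Al](C)C)CC/C(C)=C/[Al](C)C | intermediate
25 | (3S,6E)-7-iodo-2,6-dimethylhepta-1,6-dien-3-ol | C=C(C)[C@@H](O)CC/C(C)=C/I | intermediate
26 | triethyl{[(3S,6E)-7-iodo-2,6-dimethylhepta-1,6-dien-3-yl]oxy}silane | C=C(C)[C@@H](O[Si](CC)(CC)CC)CC/C(C)=C/I | intermediate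
27 | B-alkyl-9-BBN adduct of 19 (boron on C9; hydroxyls drawn free) | B3(C4CCCC3CCC4)CC[C@@]1(C)[C@H](Cc2cc(ccc2O[Si](C(C)C)(C(C)C)C(C)C)C(=O)OC(C)(C)C)C(CO)=CC[C@H]1O | intermediate
28 | tert-butyl 3-{[6-[(3E,7S)-4,8-dimethyl-7-(triethylsilyloxy)nona-3,8-dien-1-yl]-5-hydroxy-2-(hydroxymethyl)-6-methylcyclohex-2-en-1-yl]methyl}-4-(triisopropylsilyloxy)benzoate | C=C(C)[C@@H](O[Si](CC)(CC)CC)CC/C(C)=C/CC[C@@]1(C)[C@H](Cc2cc(ccc2O[Si](C(C)C)(C(C)C)C(C)C)C(=O)OC(C)(C)C)C(CO)=CC[C@H]1O | intermediate
29 | N-allyl-N-(2-nitrobenzenesulfonyl)hydrazine derived from 28 | C=C(C)[C@@H](O[Si](CC)(CC)CC)CC/C(C)=C/CC[C@@]1(C)[C@H](Cc2cc(ccc2O[Si](C(C)C)(C(C)C)C(C)C)C(=O)OC(C)(C)C)C(CN(N)S(=O)(=O)c3ccccc3[N+](=O)[O-])=CC[C@H]1O | intermediate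
30 | allylic monoalkyl diazene derived from 28 | C=C(C)[C@@H](O[Si](CC)(CC)CC)CC/C(C)=C/CC[C@@]1(C)[C@H](Cc2cc(ccc2O[Si](C(C)C)(C(C)C)C(C)C)C(=O)OC(C)(C)C)C(CN=N)=CC[C@H]1O | intermediate
31 | tert-butyl 3-{[6-[(3E,7S)-4,8-dimethyl-7-(triethylsilyloxy)nona-3,8-dien-1-yl]-5-hydroxy-6-methyl-2-methylidenecyclohexyl]methyl}-4-(triisopropylsilyloxy)benzoate | C=C(C)[C@@H](O[Si](CC)(CC)CC)CC/C(C)=C/CC[C@@]1(C)[C@H](Cc2cc(ccc2O[Si](C(C)C)(C(C)C)C(C)C)C(=O)OC(C)(C)C)C(=C)CC[C@H]1O | intermediate
32 | tert-butyl 3-{[5-bromo-6-[(3E,7S)-4,8-dimethyl-7-(triethylsilyloxy)nona-3,8-dien-1-yl]-6-methyl-2-methylidenecyclohexyl]methyl}-4-(triisopropylsilyloxy)benzoate | C=C(C)[C@@H](O[Si](CC)(CC)CC)CC/C(C)=C/CC[C@@]1(C)[C@H](Cc2cc(ccc2O[Si](C(C)C)(C(C)C)C(C)C)C(=O)OC(C)(C)C)C(=C)CC[C@@H]1Br | intermediate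
33 | trimethylsilyl ester corresponding to 32 | C=C(C)[C@@H](O[Si](CC)(CC)CC)CC/C(C)=C/CC[C@@]1(C)[C@H](Cc2cc(ccc2O[Si](C(C)C)(C(C)C)C(C)C)C(=O)O[Si](C)(C)C)C(=C)CC[C@@H]1Br | intermediate
34 | 3-{[5-bromo-6-[(3E,7S)-7-hydroxy-4,8-dimethylnona-3,8-dien-1-yl]-6-methyl-2-methylidenecyclohexyl]methyl}-4-(triisopropylsilyloxy)benzoic acid | C=C(C)[C@@H](O)CC/C(C)=C/CC[C@@]1(C)[C@H](Cc2cc(ccc2O[Si](C(C)C)(C(C)C)C(C)C)C(O)=O)C(=C)CC[C@@H]1Br | intermediate
35 | mixed 2,4,6-trichlorobenzoic anhydride of 34 | C=C(C)[C@@H](O)CC/C(C)=C/CC[C@@]1(C)[C@H](Cc2cc(ccc2O[Si](C(C)C)(C(C)C)C(C)C)C(=O)OC(=O)c3c(Cl)cc(Cl)cc3Cl)C(=C)CC[C@@H]1Br | intermediate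
36 | 15-membered macrolactone (C10=C11 E-alkene; phenol as triisopropylsilyl ether) | C=C(C)[C@@H]1CC/C(C)=C/CC[C@@]2(C)[C@H](Cc3cc(ccc3O[Si](C(C)C)(C(C)C)C(C)C)C(=O)O1)C(=C)CC[C@@H]2Br | intermediate
37 | (10S,11S)-10,11-epoxide of macrolactone 36 | C=C(C)[C@@H]1CC[C@]4(C)O[C@H]4CC[C@@]2(C)[C@H](Cc3cc(ccc3O[Si](C(C)C)(C(C)C)C(C)C)C(=O)O1)C(=C)CC[C@@H]2Br | intermediate
38 | bromophycolide E triisopropylsilyl ether | C=C(C)[C@@H]1CC[C@](C)(O)[C@H](Br)CC[C@@]2(C)[C@H](Cc3cc(ccc3O[Si](C(C)C)(C(C)C)C(C)C)C(=O)O1)C(=C)CC[C@@H]2Br | intermediate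
39 | bromophycolide E | C=C(C)[C@@H]1CC[C@](C)(O)[C@H](Br)CC[C@@]2(C)[C@H](Cc3cc(ccc3O)C(=O)O1)C(=C)CC[C@@H]2Br | target

**Step count.** Total: 27 steps. Longest linear sequence: 19 steps (steps 1–3, 5–7, 10–14, 20–27).

**Steps most likely to fail**

Step 5. The catalyst may fail to distinguish the two enantiomers of racemic diene 4 or to reinforce the nitrile-face preference, so enantiomeric purity or facial selectivity is lost. Fallback: absolute control is moved from the catalyst to the substrate. Starting from 3, the racemic enone is separated by preparative chromatography on a chiral stationary phase to give (R)-1-methyl-2-oxocyclopent-3-ene-1-carbonitrile F1. F1 is silylated as in step 3 to (R)-1-methyl-2-(triethylsilyloxy)cyclopenta-2,4-diene-1-carbonitrile F2. F2 and 6 are then combined with achiral dirhodium tetrapivalate Rh2(OPiv)4 in pentane, so that only the nitrile/methyl bias of the resolved diene operates; the route is rejoined at 8.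

Step 22. E2 elimination toward C5 or a methyl shift from C7 may outrun substitution at the neopentylic carbinol. Fallback: activation and displacement are separated. Starting from 31, triflic anhydride and 2,6-di-tert-butyl-4-methylpyridine in CH2Cl2 at −78 °C give the C6 trifluoromethanesulfonate F5. F5 is displaced with inversion by tetrabutylammonium bromide in toluene at low temperature; the route is rejoined at 32.

Step 11. Hydride may arrive externally on the open nitrile face instead of being delivered internally from the C1 carbinol, which gives the C6 epimer. Fallback: kinetic delivery is replaced by thermodynamic control. Starting from 15, the benzylic hydroxyl is removed first (Et3SiH, BF3·OEt2, as in step 12) to give methyl 6-{[5-(tert-butoxycarbonyl)-2-(triisopropylsilyloxy)phenyl]methyl}-5-cyano-5-methyl-4-oxocyclohex-1-ene-1-carboxylate F3. NaBH4/CeCl3 in MeOH at −78 °C reduces F3 mainly from the open face to the C6-epimeric alcohol F4. The carbinol centre is then equilibrated by reversible hydrogen transfer with the diruthenium hydride complex Ru2(CO)4(μ-H)(C4Ph4COHOCC4Ph4) in toluene at 70 °C to the equatorial alcohol, whose hydroxyl is trans to the pseudoaxial benzyl arm; the route is rejoined at 17.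

Further compounds
F1 | step 5 | (R)-1-methyl-2-oxocyclopent-3-ene-1-carbonitrile | N#C[C@@]1(C)CC=CC1=O
F2 | step 5 | (R)-1-methyl-2-(triethylsilyloxy)cyclopenta-2,4-diene-1-carbonitrile | N#C[C@@]1(C)C=CC=C1O[Si](CC)(CC)CC
F3 | step 11 | methyl 6-{[5-(tert-butoxycarbonyl)-2-(triisopropylsilyloxy)phenyl]methyl}-5-cyano-5-methyl-4-oxocyclohex-1-ene-1-carboxylate | N#C[C@@]1(C)[C@H](Cc2cc(ccc2O[Si](C(C)C)(C(C)C)C(C)C)C(=O)OC(C)(C)C)C(C(=O)OC)=CCC1=O
F4 | step 11 | C6 epimer of 17 (ring hydroxyl cis to methyl) | N#C[C@@]1(C)[C@H](Cc2cc(ccc2O[Si](C(C)C)(C(C)C)C(C)C)C(=O)OC(C)(C)C)C(C(=O)OC)=CC[C@@H]1O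
F5 | step 22 | C6 trifluoromethanesulfonate of 31 | C=C(C)[C@@H](O[Si](CC)(CC)CC)CC/C(C)=C/CC[C@@]1(C)[C@H](Cc2cc(ccc2O[Si](C(C)C)(C(C)C)C(C)C)C(=O)OC(C)(C)C)C(=C)CC[C@H]1OS(=O)(=O)C(F)(F)F
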